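**Retrosynthetic overview**

1. Skeleton: the C17 side chain, with both Z-olefins already in place, is C2–C18 of linoleic acid (1). With N-hydroxyphthalimide (2) as activator, the only C–C disconnection is aryl–C1′, made by decarboxylative arylation with 1-iodo-3,5-dimethoxybenzene (3) through ester 4 to give dimethyl ether 5.
2. O–CH3 disconnection: 5 is unmasked with 9-iodo-9-BBN (6) through borinate 7 to the free resorcinol 8.
3. Key disconnection, the last bond made: C16–O of the target 9 goes back to the unactivated C16–H of 8 (enantioselective ω-1 hydroxylation, which sets the only stereocentre).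
4. Rings: none is formed; the benzene ring is bought in 3.

Assumption: the P450 variant used in step 3 does not exist yet and has to be found by screening and directed evolution; this is counted as catalyst development, not as a step of the route.

**Route**

Step 1
Reactants: 1 linoleic acid [(9Z,12Z)-octadeca-9,12-dienoic acid]; 2 N-hydroxyphthalimide; 3 1-iodo-3,5-dimethoxybenzene
Product: 5 1-[(8Z,11Z)-heptadeca-8,11-dien-1-yl]-3,5-dimethoxybenzene, via redox-active ester 4 (not isolated)
Conditions: 2, i-PrN=C=N-i-Pr, DMAP (cat.), CH2Cl2, rt, Ar; evaporate; then 3, NiBr2·MeOCH2CH2OMe (10 mol%), 4,4'-di-tert-butyl-2,2'-bipyridine (10 mol%), Zn dust (2 equiv), degassed DMA, rt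
Reagents that add atoms: none
Why: Carbodiimide esterification followed by Ni-catalysed decarboxylative cross-electrophile coupling: zinc-reduced low-valent nickel transfers one electron to the phthalimide ester, which loses phthalimide anion and CO2 to give the primary C17 radical, and this is captured by the aryl–nickel species formed from 3 so that reductive elimination makes the aryl–C1′ bond; no stereocentre is created and the remote Z-olefins keep their geometry.

Step 2
Reactants: 5 1-[(8Z,11Z)-heptadeca-8,11-dien-1-yl]-3,5-dimethoxybenzene; 6 9-iodo-9-borabicyclo[3.3.1]nonane (9-iodo-9-BBN, 1 M in hexanes)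
Product: 8 5-[(8Z,11Z)-heptadeca-8,11-dien-1-yl]benzene-1,3-diol, via aryl bis(borinate) 7 (not isolated)
Conditions: 6 (2.5 equiv), hexane/CH2Cl2, 0 °C to rt; then HOCH2CH2NH2, Et2O, filter
Reagents that add atoms: none
Why: Lewis-acid-mediated aryl methyl ether cleavage (SN2 demethylation): boron binds the ether oxygen and iodide attacks the methyl group, giving MeI and the aryl borinate that ethanolamine then cleaves; this dialkylboron iodide, unlike BBr3, neither adds to nor isomerises the skipped Z,Z-diene, and no stereocentre is involved.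

Step 3
Reactants: 8 5-[(8Z,11Z)-heptadeca-8,11-dien-1-yl]benzene-1,3-diol
Product: 9 hansfordiol D = 5-[(8Z,11Z,16S)-16-hydroxyheptadeca-8,11-dien-1-yl]benzene-1,3-diol
Conditions: evolved CYP102A1 (P450 BM3) variant (clarified lysate, about 0.2 mol% P450), NADP+ (cat.), glucose dehydrogenase, D-glucose, catalase, air, KPi buffer pH 8.0, 2% DMSO, hydroxypropyl-β-cyclodextrin, 25 °C
Reagents that add atoms: dioxygen, O=O
Why: Proposed new method: enantioselective ω-1 C–H hydroxylation of a free alkylresorcinol by an evolved self-sufficient heme monooxygenase (P450 hydrogen-abstraction/oxygen-rebound hydroxylation), in which the resorcinol head sits at the mouth of the substrate channel where a fatty-acid carboxylate normally binds (R47L/Y51F open this site to a neutral head), the terminal methyl is parked in the small pocket beside the heme so that only the C16 methylene reaches the iron-oxo porphyrin radical cation, abstraction of the pro-S hydrogen and rebound with retention set 16S (pocket positions 82, 87, 263 and 328 are screened for this), and the weak doubly allylic C10–H and both Z-olefins are held further up the channel, away from iron; the closest known reaction type is the ω-1 to ω-3 hydroxylation of long-chain fatty acids, alcohols and amides by CYP102A1, together with the (S)-selective 2-hydroxylation of n-alkanes by its A328V-type variants and the (S)-selective ω-1 hydroxylation of oleic and linoleic acid by the sophorolipid enzyme CYP52M1, none of which has been shown on an alkylresorcinol or with full ω-1/S control next to a skipped diene.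

**Compound list**

1 | linoleic acid, (9Z,12Z)-octadeca-9,12-dienoic acid | CCCCC/C=C\C/C=C\CCCCCCCC(=O)O | starting material
2 | N-hydroxyphthalimide | O=C1c2ccccc2C(=O)N1O | starting material
3 | 1-iodo-3,5-dimethoxybenzene | COc1cc(I)cc(OC)c1 | starting material
4 | 1,3-dioxoisoindolin-2-yl (9Z,12Z)-octadeca-9,12-dienoate | CCCCC/C=C\C/C=C\CCCCCCCC(=O)ON1C(=O)c2ccccc2C1=O | intermediate
5 | 1-[(8Z,11Z)-heptadeca-8,11-dien-1-yl]-3,5-dimethoxybenzene | CCCCC/C=C\C/C=C\CCCCCCCc1cc(OC)cc(OC)c1 | intermediate
6 | 9-iodo-9-borabicyclo[3.3.1]nonane | IB1C2CCCC1CCC2 | starting material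
7 | 9,9'-[[5-[(8Z,11Z)-heptadeca-8,11-dien-1-yl]-1,3-phenylene]bis(oxy)]bis(9-borabicyclo[3.3.1]nonane) | CCCCC/C=C\C/C=C\CCCCCCCc1cc(OB2C3CCCC2CCC3)cc(OB2C3CCCC2CCC3)c1 | intermediate
8 | 5-[(8Z,11Z)-heptadeca-8,11-dien-1-yl]benzene-1,3-diol | CCCCC/C=C\C/C=C\CCCCCCCc1cc(O)cc(O)c1 | intermediate
9 | hansfordiol D, 5-[(8Z,11Z,16S)-16-hydroxyheptadeca-8,11-dien-1-yl]benzene-1,3-diol | C[C@H](O)CCC/C=C\C/C=C\CCCCCCCc1cc(O)cc(O)c1 | target

**Totals**

Total step count: 3. Longest linear sequence: 3 (1 → 5 → 8 → 9).

**Steps most likely to fail, and fallbacks**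

Step 3 (proposed new step). The variant may give ω-2/ω-3 alcohols, the 11,12-epoxide, ring oxidation or the 16R alcohol, and may take many rounds of evolution. The fallback uses known chemistry only, sets out from 3 and comes back at 9; the stereocentre is then set by enzymatic ketone reduction instead of C–H oxidation. Compound 3 is coupled with ethyl 8-bromooctanoate by Ni-catalysed cross-electrophile coupling (NiI2, 4,4'-di-tert-butyl-2,2'-bipyridine, pyridine, NaI, Zn, DMPU, 60 °C) to give ethyl 8-(3,5-dimethoxyphenyl)octanoate F1. Reduction with i-Bu2AlH (toluene, −78 °C) gives 8-(3,5-dimethoxyphenyl)octanal F2. A Z-selective Wittig reaction with the ylide from (3,3-diisopropoxypropyl)triphenylphosphonium bromide (NaN(SiMe3)2, THF, −78 °C) gives 1-[(8Z)-11,11-di(propan-2-yloxy)undec-8-en-1-yl]-3,5-dimethoxybenzene F3. Mild acetal hydrolysis (TsOH cat., THF/H2O) gives (3Z)-11-(3,5-dimethoxyphenyl)undec-3-enal F4, which is used at once. A second Z-selective Wittig reaction with the ylide from (hex-5-en-1-yl)triphenylphosphonium bromide gives 1-[(8Z,11Z)-heptadeca-8,11,16-trien-1-yl]-3,5-dimethoxybenzene F5. Tsuji–Wacker oxidation of the terminal olefin only (PdCl2, CuCl, O2, DMF/H2O) gives (6Z,9Z)-17-(3,5-dimethoxyphenyl)heptadeca-6,9-dien-2-one F6. A Prelog-selective alcohol dehydrogenase or commercial (S)-selective ketoreductase, with the cofactor recycled by i-PrOH, gives (2S,6Z,9Z)-17-(3,5-dimethoxyphenyl)heptadeca-6,9-dien-2-ol F7. Nucleophilic demethylation (NaSEt, DMF, 130 °C) then gives 9.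

Step 1. The primary radical may abstract a doubly allylic hydrogen, nickel hydrides may move the skipped diene into conjugation, or the aryl iodide may homocouple. The fallback sets out from 1 and comes back at 5; it replaces the one-pot nickel/zinc radical coupling by a nickel-free borylation and a two-electron palladium coupling. Compounds 1 and 2 are condensed as in step 1, but ester 4 is isolated by a short silica plug. Photochemical decarboxylative borylation of 4 (bis(catecholato)diboron, DMA, blue LEDs, rt; then pinacol, Et3N) gives 2-[(8Z,11Z)-heptadeca-8,11-dien-1-yl]-4,4,5,5-tetramethyl-1,3,2-dioxaborolane F8. Suzuki–Miyaura coupling of F8 with 3 (Pd(OAc)2, RuPhos, K3PO4, toluene/H2O, 80 °C) gives 5.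

Step 2. The second demethylation may stall, or traces of HI may add to or isomerise the diene. The fallback sets out from 1 and comes back at 8; it avoids ether cleavage altogether by changing to fluoride-labile silyl ethers. Commercial 5-iodoresorcinol (Oc1cc(O)cc(I)c1) is silylated (t-BuMe2SiCl, imidazole, DMF) to 1-iodo-3,5-bis(tert-butyldimethylsilyloxy)benzene F9. Compound 1 is taken through the conditions of step 1 with F9 in place of 3 to give 1-[(8Z,11Z)-heptadeca-8,11-dien-1-yl]-3,5-bis(tert-butyldimethylsilyloxy)benzene F10. Desilylation with n-Bu4NF/AcOH (THF, 0 °C) gives 8.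

**Further compounds**

F1 | step 3 | ethyl 8-(3,5-dimethoxyphenyl)octanoate | CCOC(=O)CCCCCCCc1cc(OC)cc(OC)c1
F2 | step 3 | 8-(3,5-dimethoxyphenyl)octanal | O=CCCCCCCCc1cc(OC)cc(OC)c1
F3 | step 3 | 1-[(8Z)-11,11-di(propan-2-yloxy)undec-8-en-1-yl]-3,5-dimethoxybenzene | CC(C)OC(C/C=C\CCCCCCCc1cc(OC)cc(OC)c1)OC(C)C
F4 | step 3 | (3Z)-11-(3,5-dimethoxyphenyl)undec-3-enal | O=CC/C=C\CCCCCCCc1cc(OC)cc(OC)c1
F5 | step 3 | 1-[(8Z,11Z)-heptadeca-8,11,16-trien-1-yl]-3,5-dimethoxybenzene | C=CCCC/C=C\C/C=C\CCCCCCCc1cc(OC)cc(OC)c1
F6 | step 3 | (6Z,9Z)-17-(3,5-dimethoxyphenyl)heptadeca-6,9-dien-2-one | CC(=O)CCC/C=C\C/C=C\CCCCCCCc1cc(OC)cc(OC)c1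
F7 | step 3 | (2S,6Z,9Z)-17-(3,5-dimethoxyphenyl)heptadeca-6,9-dien-2-ol | C[C@H](O)CCC/C=C\C/C=C\CCCCCCCc1cc(OC)cc(OC)c1
F8 | step 1 | 2-[(8Z,11Z)-heptadeca-8,11-dien-1-yl]-4,4,5,5-tetramethyl-1,3,2-dioxaborolane | CCCCC/C=C\C/C=C\CCCCCCCB1OC(C)(C)C(C)(C)O1
F9 | step 2 | 1-iodo-3,5-bis(tert-butyldimethylsilyloxy)benzene | CC(C)(C)[Si](C)(C)Oc1cc(I)cc(O[Si](C)(C)C(C)(C)C)c1
F10 | step 2 | 1-[(8Z,11Z)-heptadeca-8,11-dien-1-yl]-3,5-bis(tert-butyldimethylsilyloxy)benzene | CCCCC/C=C\C/C=C\CCCCCCCc1cc(O[Si](C)(C)C(C)(C)C)cc(O[Si](C)(C)C(C)(C)C)c1
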